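## Retrosynthetic overview

1. Target 14 ⇐ 13 (phenol acetate removal) ⇐ enone 9 + acid 10: the C6–O ester bond is made directly on the γ-CH2 of the enone by an oxidative C–O coupling (key step, sets C6).
2. 9 ⇐ 8 ⇐ 7: the seven-membered ring is closed by ring-closing metathesis (C7=C8), then the C9 alcohol is oxidised to the ketone.
3. 7 ⇐ 6 ⇐ 5 ⇐ 4: isopropenyl addition to a C9 aldehyde (unmasked acetal); the C4 carbinol comes from isopropyl addition to the cyclopentanone.
4. 4 ⇐ 1 + 2 + allyl iodide: asymmetric conjugate addition and enolate allylation set C1 and C5 (future trans ring fusion).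
5. Ring order: the cyclopentane is bought (1); the cycloheptene ring is formed second (step 5).

Numbering used (daucane): C1 = ring-fusion carbon with the angular methyl, C2 and C3 = cyclopentane CH2 groups, C4 = carbinol carbon with the isopropyl group, C5 = ring-fusion CH, C6 = ester carbon, C7=C8 (methyl on C8), C9 = ketone, C10 = CH2. β = face of the C1 methyl, α = face of H5. The target is (1R,4R,5S,6S): trans-fused, 4β-OH, 6α-ester.

Assumption: 2 (0.5 M in THF) and 10 (trans-4-acetoxycinnamic acid) are bought as catalogue compounds.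

## Route

Step 1
Reactants: 1 3-methylcyclopent-2-en-1-one; 2 (1,3-dioxolan-2-ylmethyl)magnesium bromide
Product: 4 (2R,3R)-2-allyl-3-(1,3-dioxolan-2-ylmethyl)-3-methylcyclopentan-1-one, via magnesium enolate 3 (not isolated)
Conditions: Cu(OTf)2 (5 mol%), chiral hydroxyalkyl imidazolinium salt (N-mesityl, N′-leucinol-derived NHC precursor, antipode giving 3R, 6 mol%), 2 (1.3 equiv, slow addition), Et2O, −30 °C; then allyl iodide (3 equiv), DMPU, −30 °C → rt
Reagents that add atoms: allyl iodide, C=CCI
Why: Copper/NHC-catalysed asymmetric conjugate addition of a Grignard reagent to a β-methyl cyclic enone sets the quaternary C1 (R) by ligand control, and the magnesium enolate is C-allylated anti to the bulkier dioxolanylmethyl arm (syn to the methyl), which fixes C5 and the later trans ring fusion (tandem conjugate addition–enolate alkylation).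

Step 2
Reactants: 4 (2R,3R)-2-allyl-3-(1,3-dioxolan-2-ylmethyl)-3-methylcyclopentan-1-one
Product: 5 (1R,2R,3R)-2-allyl-3-(1,3-dioxolan-2-ylmethyl)-3-methyl-1-(propan-2-yl)cyclopentan-1-ol
Conditions: LaCl3·2LiCl (1.0 equiv), i-PrMgCl (1.5 equiv), THF, 0 °C; then H2O
Reagents that add atoms: isopropylmagnesium chloride, CC(C)[Mg]Cl
Why: Lanthanum-promoted Grignard 1,2-addition suppresses enolisation and reduction, and the nucleophile enters trans to the adjacent C5 allyl group (α-face), giving the 4β-hydroxyl cis to the angular methyl.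

Step 3
Reactants: 5 (1R,2R,3R)-2-allyl-3-(1,3-dioxolan-2-ylmethyl)-3-methyl-1-(propan-2-yl)cyclopentan-1-ol
Product: 6 2-[(1R,2R,3R)-2-allyl-3-hydroxy-1-methyl-3-(propan-2-yl)cyclopentyl]acetaldehyde
Conditions: TsOH·H2O (10 mol%), THF/H2O (4:1), 45 °C
Reagents that add atoms: water, O
Why: Acid-catalysed acetal hydrolysis frees the C9 aldehyde; the trans-placed tertiary hydroxyl cannot form a lactol and survives the mild aqueous acid, and no stereocentre is touched.

Step 4
Reactants: 6 2-[(1R,2R,3R)-2-allyl-3-hydroxy-1-methyl-3-(propan-2-yl)cyclopentyl]acetaldehyde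
Product: 7 (2RS)-1-[(1R,2R,3R)-2-allyl-3-hydroxy-1-methyl-3-(propan-2-yl)cyclopentyl]-3-methylbut-3-en-2-ol
Conditions: isopropenylmagnesium bromide (2.5 equiv), THF, −78 → 0 °C; then H2O
Reagents that add atoms: isopropenylmagnesium bromide, CC(=C)[Mg]Br
Why: Grignard 1,2-addition to the unhindered aldehyde brings in C8, its methyl and the second metathesis terminus; the C9 carbinol epimers do not matter because C9 is oxidised in step 6.

Step 5
Reactants: 7 (2RS)-1-[(1R,2R,3R)-2-allyl-3-hydroxy-1-methyl-3-(propan-2-yl)cyclopentyl]-3-methylbut-3-en-2-ol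
Product: 8 (1R,4R,5R,9RS)-dauc-7-ene-4,9-diol
Conditions: second-generation Grubbs catalyst RuCl2(=CHPh)(PCy3)(H2IMes) (5 mol%), CH2Cl2 (5 mM), 40 °C
Reagents that add atoms: none
Why: Ring-closing metathesis between the allyl group and the 1,1-disubstituted alkene of the allylic alcohol closes the seven-membered ring as the trisubstituted C7=C8 alkene, the trans fusion being already fixed on the cyclopentane.

Step 6
Reactants: 8 (1R,4R,5R,9RS)-dauc-7-ene-4,9-diol
Product: 9 (1R,4R,5R)-4-hydroxydauc-7-en-9-one
Conditions: Dess–Martin periodinane (1.3 equiv), CH2Cl2, 0 °C → rt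
Reagents that add atoms: none
Why: Dess–Martin oxidation converts both epimers of the secondary allylic alcohol into the enone, while the tertiary C4 hydroxyl cannot be oxidised.

Step 7
Reactants: 9 (1R,4R,5R)-4-hydroxydauc-7-en-9-one; 10 (2E)-3-(4-acetoxyphenyl)prop-2-enoic acid
Product: 13 (1R,4R,5S,6S)-4-hydroxy-9-oxodauc-7-en-6-yl (2E)-3-(4-acetoxyphenyl)prop-2-enoate, via dienol 11 (not isolated), via 6-iodo enone 12 (not isolated)
Conditions: Bu4NI (20 mol%), t-BuOOH (2.0 equiv, 5.5 M in decane), 10 (1.3 equiv), EtOAc, 50 °C, dark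
Reagents that add atoms: none
Why: Proposed new method: a vinylogous (γ-selective) ammonium hypoiodite-catalysed oxidative C–O coupling of an enone with a carboxylic acid, the closest known reaction being the Bu4NI/t-BuOOH-catalysed α-oxyacylation of simple saturated ketones with carboxylic acids, which has not been shown at the γ-position of an enone; under the acidic conditions 9 enolises through its γ-CH2 to the extended dienol 11 (the α′-CH2 is neopentyl and would give only a cross-conjugated enol), hypoiodite formed in the flask iodinates the dienol terminus to the allylic iodide 12, the C6 epimers of 12 interconvert by iodide exchange, and the ammonium carboxylate of 10 displaces the pseudo-axial 6β-iodide in an SN2 step from the open α-face (anti to the angular methyl), so the C6–O bond forms with the ester equatorial and cis to H5 (6S) while iodide returns to the cycle.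

Step 8
Reactants: 13 (1R,4R,5S,6S)-4-hydroxy-9-oxodauc-7-en-6-yl (2E)-3-(4-acetoxyphenyl)prop-2-enoate
Product: 14 (1R,4R,5S,6S)-4-hydroxy-9-oxodauc-7-en-6-yl (2E)-3-(4-hydroxyphenyl)prop-2-enoate
Conditions: NH4OAc (8 equiv), MeOH, rt
Reagents that add atoms: none
Why: Mild ammonium acetate-mediated methanolysis cleaves the activated aryl acetate chemoselectively (an aryloxide leaves far more easily than the hindered secondary alkoxide), leaving the cinnamate ester, the enone and all four stereocentres untouched.

## Compound list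

1 | 3-methylcyclopent-2-en-1-one | CC1=CC(=O)CC1 | starting material
2 | (1,3-dioxolan-2-ylmethyl)magnesium bromide | Br[Mg]CC1OCCO1 | starting material
3 | bromomagnesium (3R)-3-(1,3-dioxolan-2-ylmethyl)-3-methylcyclopent-1-en-1-olate | C[C@]1(CC2OCCO2)CCC(O[Mg]Br)=C1 | intermediate
4 | (2R,3R)-2-allyl-3-(1,3-dioxolan-2-ylmethyl)-3-methylcyclopentan-1-one | C=CC[C@@H]1[C@](C)(CCC1=O)CC2OCCO2 | intermediate
5 | (1R,2R,3R)-2-allyl-3-(1,3-dioxolan-2-ylmethyl)-3-methyl-1-(propan-2-yl)cyclopentan-1-ol | C=CC[C@@H]1[C@](C)(CC[C@@]1(O)C(C)C)CC2OCCO2 | intermediate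
6 | 2-[(1R,2R,3R)-2-allyl-3-hydroxy-1-methyl-3-(propan-2-yl)cyclopentyl]acetaldehyde | C=CC[C@@H]1[C@](C)(CC[C@@]1(O)C(C)C)CC=O | intermediate
7 | (2RS)-1-[(1R,2R,3R)-2-allyl-3-hydroxy-1-methyl-3-(propan-2-yl)cyclopentyl]-3-methylbut-3-en-2-ol | C=CC[C@@H]1[C@](C)(CC[C@@]1(O)C(C)C)CC(O)C(C)=C | intermediate
8 | (1R,4R,5R,9RS)-dauc-7-ene-4,9-diol (trans-fused, 4β-OH, C9 epimers) | CC1=CC[C@@H]2[C@](C)(CC[C@@]2(O)C(C)C)CC1O | intermediate
9 | (1R,4R,5R)-4-hydroxydauc-7-en-9-one | CC1=CC[C@@H]2[C@](C)(CC[C@@]2(O)C(C)C)CC1=O | intermediate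
10 | (2E)-3-(4-acetoxyphenyl)prop-2-enoic acid | CC(=O)Oc1ccc(/C=C/C(=O)O)cc1 | starting material
11 | (1R,4R,5R)-dauca-6,8-diene-4,9-diol (extended dienol of 9) | CC1C=C[C@@H]2[C@](C)(CC[C@@]2(O)C(C)C)CC=1O | intermediate
12 | (1R,4R,5R,6RS)-4-hydroxy-6-iododauc-7-en-9-one (interconverting C6 epimers) | CC1=CC(I)[C@@H]2[C@](C)(CC[C@@]2(O)C(C)C)CC1=O | intermediate
13 | (1R,4R,5S,6S)-4-hydroxy-9-oxodauc-7-en-6-yl (2E)-3-(4-acetoxyphenyl)prop-2-enoate | CC1=C[C@H](OC(=O)/C=C/c2ccc(OC(C)=O)cc2)[C@@H]2[C@](C)(CC[C@@]2(O)C(C)C)CC1=O | intermediate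
14 | (1R,4R,5S,6S)-4-hydroxy-9-oxodauc-7-en-6-yl (2E)-3-(4-hydroxyphenyl)prop-2-enoate = (3R,3aS,4S,8aR)-3-hydroxy-6,8a-dimethyl-7-oxo-3-(propan-2-yl)-1,2,3,3a,4,7,8,8a-octahydroazulen-4-yl (2E)-3-(4-hydroxyphenyl)prop-2-enoate | CC1=C[C@H](OC(=O)/C=C/c2ccc(O)cc2)[C@@H]2[C@](C)(CC[C@@]2(O)C(C)C)CC1=O | target

## Step count and risks

Total step count: 8. Longest linear sequence: 8 steps (1 → 14).

The three steps most likely to fail:

**Step 1.** The alkylcopper formed from 2 carries a β-alkoxy group and may eliminate. Grignard additions of this class to five-membered enones often give only about 80–90% ee. The methyl and CH2-dioxolane arms may not differ enough for clean trans allylation. Fallback (sets out from 2, comes back at 3): the order in which the two C1 substituents arrive is reversed. Grignard 2 is added in 1,2-fashion, without copper, to purchased 3-ethoxycyclopent-2-en-1-one to give 1-(1,3-dioxolan-2-ylmethyl)-3-ethoxycyclopent-2-en-1-ol F1. Brief cold dilute-acid work-up (Stork–Danheiser transposition) turns this into 3-(1,3-dioxolan-2-ylmethyl)cyclopent-2-en-1-one F2. Conjugate addition of MeMgBr to F2 with the same Cu(OTf)2/NHC system (opposite ligand antipode) then gives the same magnesium enolate 3, which is allylated as in step 1. A minor C5 epimer of 4 can be recycled by base equilibration, since allyl trans to the larger arm is favoured.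

**Step 2.** A secondary Grignard reagent on an α-branched, enolisable cyclopentanone can give enolisation, reduction, or the wrong face. Fallback (sets out from 4, comes back at 5): the bond is made in a samarium Barbier reaction instead of with a preformed basic organometallic. Ketone 4 and 2-iodopropane (3 equiv) are added to SmI2 (4 equiv) with NiI2 (2 mol%) in THF at 0 °C → rt. The weakly basic alkylsamarium adds from the same α-face to give 5. New compounds on the way: none F0.

**Step 7 (proposed new step).** Possible failures are α′- or C8-functionalisation, attack on the wrong face of C6, over-oxidation of the product, or radical chemistry from a hypoiodite of the tertiary alcohol (hence the dark). Fallback with known chemistry (sets out from 9, comes back at 13): TMSOTf/Et3N in CH2Cl2 converts 9 into the extended, doubly silylated dienol ether (1R,4R,5R)-4,9-bis(trimethylsilyloxy)dauca-6,8-diene F3. Vinylogous Rubottom oxidation with dimethyldioxirane (acetone, −40 °C), with attack at the diene terminus C6 from the α-face, followed by dilute HCl work-up, gives (1R,4R,5S,6S)-4,6-dihydroxydauc-7-en-9-one F4. Steglich esterification of its secondary allylic hydroxyl with 10 (EDC·HCl, catalytic DMAP, CH2Cl2) gives 13; the tertiary hydroxyl does not acylate.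

## Further compounds

F1 | step 1 | 1-(1,3-dioxolan-2-ylmethyl)-3-ethoxycyclopent-2-en-1-ol (racemic) | CCOC1=CC(O)(CC2OCCO2)CC1
F2 | step 1 | 3-(1,3-dioxolan-2-ylmethyl)cyclopent-2-en-1-one | O=C1C=C(CC2OCCO2)CC1
F0 | step 2 | none | none
F3 | step 7 | (1R,4R,5R)-4,9-bis(trimethylsilyloxy)dauca-6,8-diene | CC1C=C[C@@H]2[C@](C)(CC[C@@]2(O[Si](C)(C)C)C(C)C)CC=1O[Si](C)(C)C
F4 | step 7 | (1R,4R,5S,6S)-4,6-dihydroxydauc-7-en-9-one | CC1=C[C@H](O)[C@@H]2[C@](C)(CC[C@@]2(O)C(C)C)CC1=O
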